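Conventions: compound numbers are those of the steps and of the list after them. Bicyclic compounds carry azulene locants: ring A (five-membered) is C1–C2–C3–C3a–C8a, ring B (seven-membered) is C3a–C4–C5–C6–C7–C8–C8a. β is the face of H-8a, α the face of H-3a. Descriptors in the names refer to these locants.

## Analysis of the target

Target 30 is a trans-fused bicyclo[5.3.0]decane. Ring A is a cyclopentane with a methyl group on C2 and a trisubstituted epoxide across C2–C3; ring B is a cycloheptane with a methyl carbinol at C5, a secondary 4-hydroxybenzoate at C7 and an isopropyl group at C8. There are seven stereocentres, C2, C3, C3a, C5, C7, C8 and C8a (2R,3S,3aS,5R,7S,8S,8aR). H-8a is β and H-3a is α; the isopropyl group is β and equatorial; the ester oxygen on C7 is α and equatorial, trans to the isopropyl group; the C5 hydroxyl is β and axial, trans to O-7 and cis to the β epoxide oxygen. The epoxide is acid-labile, the tertiary alcohol eliminates easily, and the aryl ester and free phenol limit base, hydride and organometallic reagents late in the route. The hard points are the trans fusion of a five- to a seven-membered ring, the closure of ring B, the trans-1,3 relationship of O-5 and O-7 (no cyclic protecting group, no single hydroxyl-directed step), and the choice of face on a nearly flat cyclopentene. The strategy rests on C3a and C8a: they are vicinal trans methines of ring A, C8a is bonded to the isopropyl-bearing C8, C3a to the C4 methylene of ring B, and their ring A neighbour C3 carries oxygen. With C3 as a carbonyl carbon this is the pattern left in a cyclopentanone by conjugate addition at the β-carbon (C8a) followed by alkylation of the enolate at the α-carbon (C3a).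

## Retrosynthetic reasoning

**30 ⇒ 29 ⇒ 28.** The phenol is unmasked last (O–Si bond). Before that the two C–O bonds of the epoxide are cut, which leads to alkene 28. The β-axial C5 hydroxyl of 28 is bishomoallylic to C2=C3 and sits on the face that must receive oxygen, so a metal-bound peroxide can be delivered from it. The forward step has to set C2 and C3 together and leave the ester and silyl ether alone.

**28 ⇒ 24 + 27.** The ester C–O bond is cut late, so that no enolate, hydride or hydrazone chemistry has to pass an aryl ester. Diol 24 has one secondary equatorial and one tertiary axial hydroxyl, so the acylation selects by itself. Acid 27 comes from 25 by silylation.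

**24 ⇒ 23 ⇒ 22.** The C7–H bond is cut. In hydroxy ketone 23 the C5 hydroxyl can carry a borohydride and deliver hydride to the β face of C7, which gives exactly the trans-1,3-diol. 23 comes from cis-diol 22 by oxidation of its only secondary alcohol. This detour is the price for using the C7 hydroxyl first as a directing group in the opposite configuration; it also places C8 next to a carbonyl once more.

**22 ⇒ 21 ⇒ 20.** At C5 the C–O bond and one C–H bond of the methyl group are cut, leading back to the methylidene group of 20 through spiro-epoxide 21. The β-axial C7 hydroxyl of 20 is homoallylic and 1,3-diaxial to the exocyclic carbon, so oxygen is delivered to the β face; hydride then opens the epoxide at its CH2 end. Simple hydration would give no control here.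

**20 ⇒ 18 ⇒ 17 ⇒ 13.** The ring A alkene is traced to the C3 ketone: the C2–CH2 bond is cut, and the C2=C3 alkene with its methyl group comes from reductive 1,3-transposition of the tosylhydrazone 18 of exocyclic enone 17. Methylation and dehydration of 13 would leave the regiochemistry between C2 and C3a open; the transposition fixes it by mechanism. The sequence is placed after ring B closure, because a ring A alkene would compete for the activated aldehyde, and before the C5 hydroxyl exists, because that hydroxyl could bridge onto the C3 ketone.

**13 ⇒ 12 ⇒ 11.** Ring B is opened at C6–C7. In the forward direction aldehyde 11 and its 1,1-disubstituted alkene close the seven-membered ring by a carbonyl-ene reaction. This bond is chosen because its formation delivers at once the C7 hydroxyl and the C5 methylidene group, the two handles the later steps need. The ketone is carried as the dioxolane of 12.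

**11 ⇒ 10 ⇒ 9.** Only oxidation level and protection change: aldehyde from ester, ketal from ketone.

**9 ⇒ 3 + 6 + 5.** The C8–C8a and C3a–C4 bonds are cut. Forward, ketene acetal 3 adds to enone 6 under a chiral Lewis acid to give silyl enol ether 7; its enolate 8 is alkylated by iodide 5 anti to the new substituent. The step fixes the trans ring fusion, the hardest relative configuration, in the first C–C bond-forming operation and attaches the carbons of both arms of ring B. 3 comes from ester 1, 5 from bromide 4.

## Alternatives that were turned down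

**Alternative 1: low-valent titanium coupling closing ring A.**
- Disconnection: the C2=C3 double bond of the cyclopentene. Keto-aldehyde A1, a cycloheptane with trans-vicinal 2-oxopropyl (C8a) and formyl (C3a) groups, would be cyclised with TiCl3/Zn–Cu (low-valent titanium, McMurry coupling) to cyclopentene A2.
- For it: the alkene and its methyl group are placed between C2 and C3 without ambiguity, and intramolecular carbonyl coupling to five-membered rings is dependable. On this point it is stronger than the chosen route, which needs steps 8 to 10.
- Against it: all difficulty moves into A1, a cycloheptane with five stereocentres for which the plan offers no ring-forming logic. The formyl-bearing C3a is epimerisable under hot, Lewis-acidic titanium conditions, so the future ring fusion can scramble. The isopropylidene group drawn in A1 and A2 links O-5 and O-7, which lie on opposite faces of ring B in the target configuration; a six-membered ketal cannot span trans-1,3 positions of a seven-membered ring, so two separate robust protecting groups (one on a tertiary alcohol) would be needed.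
- Comparison: the chosen route offers in its place the trans fusion set at the start from three simple components under catalyst control, and one cyclisation for ring B.

**Alternative 2: nickel alkylative ynal cyclisation.**
- Disconnection: the C7–C8 bond and one C–CH3 bond of the isopropyl group. Ynal A3 (propynyl on C8a, aldehyde chain with the C5 silyloxy centre on C3a) would be cyclised with Ni(cod)2 (zerovalent nickel) and Me2Zn to allylic alcohol A4 with an exocyclic isopropylidene group.
- For it: ring B, the C7 carbinol and the full isopropyl carbon set arise in one catalytic step, and the symmetric isopropylidene raises no geometry question. The C7 hydroxyl of A4 could direct hydrogenation with [Ir(cod)(PCy3)(py)]PF6 so that H-8 ends cis to O-7, the relationship of 30. This is more direct for C7/C8 than the oxidation and reduction of steps 13 and 14.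
- Against it: such cyclisations are at their best for five- and six-membered rings; a seven-membered closure through a flexible tether leaves C7 to remote control. Hydrogenation of a tetrasubstituted alkene next to the ring fusion is slow. A3 needs the tertiary C5 centre to be set in an open chain, 1,3 to C3a, without a good handle. Ring A still needs the ketone-to-methylcyclopentene work.
- Comparison: A3 would itself be made most sensibly by the same cyclopentenone difunctionalisation, so this plan keeps the risk of the chosen key step and adds a second risky ring closure. The chosen route sets C8 in the key step and C5 by relay from the ring.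

**Alternative 3: Pauson–Khand bicyclisation.**
- Disconnection: the ring-fusion bond C3a–C8a and both bonds to C2. Enyne A5 would be treated with Co2(CO)8 (zerovalent cobalt) to give bicyclic enone A6, closing rings A and B in one operation.
- For it: three C–C bonds and both rings in one step, from an open-chain precursor whose C5, C7 and C8 centres can be made by reliable acyclic methods. In bond-forming economy it is stronger than the chosen route.
- Against it: intramolecular Pauson–Khand reactions form five- and six-membered second rings well, seven-membered ones only with a conformational constraint. The constraint drawn here, the ketal of A5, would have to span the trans-disposed O-5 and O-7 of ring B in A6, which is geometrically excluded. In A6 the C3=C3a bond is unsaturated, so C3a and the trans fusion are not set and would depend on a later reduction. The carbonyl sits on C2, so methyl addition and a regioselective dehydration toward C3 would follow. C8a relative to C8 is decided in the cyclisation with uncertain control.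
- Comparison: the chosen route uses ring-forming events of established ring size and builds the trans fusion in at the start.

Key step: step 3

Assumption on the chemistry: the (R)-configured oxazaborolidinium ion is taken to leave open the Re face of C-β of 6 (the face that leads to 8aR); if the sense were the opposite, its enantiomer would be used with nothing else changed.

## Route

Step 1
Reactants: 1 methyl 3-methylbutanoate
Product: 3 (E)-1-methoxy-3-methyl-1-(trimethylsilyloxy)but-1-ene, via lithium enolate 2 (not isolated)
Conditions: LiN(iPr)2, THF, −78 °C; Me3SiCl, −78 °C → rt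
Reagents that add atoms: chlorotrimethylsilane, C[Si](C)(C)Cl
Why: Deprotonation of the ester by the lithium amide in THF without polar cosolvent passes through a closed transition state that puts the isopropyl group trans to O–Li in 2; O-silylation keeps this geometry and gives the (E)-silyl ketene acetal, which is distilled and used at once.

Step 2
Reactants: 4 3-bromo-2-methylprop-1-ene
Product: 5 3-iodo-2-methylprop-1-ene
Conditions: NaI, acetone, rt, dark
Reagents that add atoms: sodium iodide, [Na+].[I-]
Why: Finkelstein halide exchange, driven by precipitation of NaBr from acetone; the allylic iodide is the more reactive electrophile needed for a fast, cold C-alkylation in step 3.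

Step 3
Reactants: 3 (E)-1-methoxy-3-methyl-1-(trimethylsilyloxy)but-1-ene; 6 cyclopent-2-en-1-one; 5 3-iodo-2-methylprop-1-ene
Product: 9 methyl (2S)-3-methyl-2-[(1R,2S)-2-(2-methylprop-2-en-1-yl)-3-oxocyclopentyl]butanoate, via silyl enol ether 7 (not isolated), via sulfonium enolate 8 (not isolated)
Conditions: triflimide salt of N-protonated (R)-1-(2-methylphenyl)-3,3-diphenyltetrahydro-1H,3H-pyrrolo[1,2-c][1,3,2]oxazaborole (20 mol %), Ph3PO (25 mol %), PhMe, −20 °C; then (Me2N)3S+ Me3SiF2−, THF, −78 °C; then 5, −78 → −30 °C
Reagents that add atoms: none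
Why: The cationic boron binds the carbonyl oxygen of 6, ketene acetal 3 adds to the β-carbon (Mukaiyama–Michael addition) and the silyl group passes to the enolate oxygen, helped by Ph3PO, to give enol ether 7. Fluoride from the difluorosilicate then cleaves the O–Si bond at −78 °C to give the regiodefined metal-free enolate 8, which is C-alkylated by allylic iodide 5; the closest known reaction type is the vicinal difunctionalisation of a cyclic enone by Mukaiyama–Michael addition and regiospecific alkylation of the derived silyl enol ether. No ring closes; the C8–C8a and C3a–C4 bonds form. C8a is set by the catalyst, whose aryl groups cover one face of the bound enone so that attack on the Re face of C-β gives 8aR. C8 is set by the relative topicity in the open transition state: the hydrogen of the nucleophilic carbon should point into the ring sector, the isopropyl group away from the enone α-carbon and the flat acetal carbon over the enone, with the (E) geometry placing the silyloxy group on the carbonyl side, which leads to 2S. C3a is set by the substituent on C8a, since the iodide approaches the enolate anti to it; trans is also the more stable arrangement, so any equilibration converges. The step needs 1,4- over 1,2-addition (soft silyl nucleophile, Lewis-acid activation), C- over O-alkylation (soft allylic iodide) and single alkylation at C3a (preformed enol ether, low temperature). The methyl ester is spared because fluoride, not an alkyllithium, liberates the enolate.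

Step 4
Reactants: 9 methyl (2S)-3-methyl-2-[(1R,2S)-2-(2-methylprop-2-en-1-yl)-3-oxocyclopentyl]butanoate
Product: 10 methyl (2S)-3-methyl-2-[(6S,7R)-6-(2-methylprop-2-en-1-yl)-1,4-dioxaspiro[4.4]nonan-7-yl]butanoate
Conditions: Me3SiOCH2CH2OSiMe3, Me3SiOTf (cat.), CH2Cl2, −78 → −20 °C
Reagents that add atoms: 1,2-bis(trimethylsilyloxy)ethane, C[Si](C)(C)OCCO[Si](C)(C)C
Why: Acetalisation by silyl transfer runs cold and aprotic, so the 1,1-disubstituted alkene does not migrate and C3a is not epimerised; the ketone must be masked before hydride and Lewis acid are used.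

Step 5
Reactants: 10 methyl (2S)-3-methyl-2-[(6S,7R)-6-(2-methylprop-2-en-1-yl)-1,4-dioxaspiro[4.4]nonan-7-yl]butanoate
Product: 11 (2S)-3-methyl-2-[(6S,7S)-6-(2-methylprop-2-en-1-yl)-1,4-dioxaspiro[4.4]nonan-7-yl]butanal
Conditions: iBu2AlH, CH2Cl2, −78 °C; MeOH, then aq potassium sodium tartrate
Reagents that add atoms: none
Why: Partial reduction of an ester by a dialkylaluminium hydride: at −78 °C the aluminium hemiacetal of the α-branched ester is stable and releases the aldehyde only on work-up, and nothing basic is present that could enolise C8.

Step 6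
Reactants: 11 (2S)-3-methyl-2-[(6S,7S)-6-(2-methylprop-2-en-1-yl)-1,4-dioxaspiro[4.4]nonan-7-yl]butanal
Product: 12 (3aS,7R,8S,8aS)-3,3-(ethylenedioxy)-5-methylidene-8-(propan-2-yl)decahydroazulen-7-ol
Conditions: Me2AlCl (2.5 equiv), CH2Cl2, −78 → −20 °C; aq potassium sodium tartrate
Reagents that add atoms: none
Why: Carbonyl-ene cyclisation with the tether on the central carbon of the ene unit: the terminal alkene carbon attacks the Lewis-acid-bound aldehyde carbon (C6–C7 bond, ring B) while a methyl hydrogen passes to oxygen, and Me2AlCl removes the product proton as methane. In the chair-like bridged transition state the C7–O bond and the hydrogen-donating methyl group are 1,3-diaxial on the β face and the isopropyl group is equatorial, so the hydroxyl should emerge axial and β, cis to the isopropyl group.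

Step 7
Reactants: 12 (3aS,7R,8S,8aS)-3,3-(ethylenedioxy)-5-methylidene-8-(propan-2-yl)decahydroazulen-7-ol
Product: 13 (3aS,7R,8S,8aS)-7-hydroxy-5-methylidene-8-(propan-2-yl)octahydroazulen-3(2H)-one
Conditions: PPTS, acetone/H2O, 50 °C
Reagents that add atoms: water, O
Why: Acid-catalysed hydrolysis of the dioxolane under weakly acidic pyridinium catalysis; the homoallylic alcohol and the methylidene group are stable to it and the mild acid limits enolisation toward C3a.

Step 8
Reactants: 13 (3aS,7R,8S,8aS)-7-hydroxy-5-methylidene-8-(propan-2-yl)octahydroazulen-3(2H)-one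
Product: 17 (3aS,7R,8S,8aS)-7-hydroxy-2,5-dimethylidene-8-(propan-2-yl)octahydroazulen-3(2H)-one, via dilithium alkoxide enolate 14 (not isolated), via Mannich base 15 (not isolated), via trimethylammonium iodide 16 (not isolated)
Conditions: LiN(iPr)2 (2.2 equiv), THF, −78 °C; CH2=NMe2+ I−, −78 °C → rt; MeI, CH2Cl2, rt; aq NaHCO3, CH2Cl2, rt
Reagents that add atoms: N,N-dimethylmethyleneiminium iodide, C=[N+](C)C.[I-]
Why: After the hydroxyl, the amide base removes a proton kinetically from the C2 methylene and not from the hindered C3a methine, so the ring fusion is untouched; the enolate is aminomethylated (Mannich reaction with a preformed iminium salt). Quaternisation and mild-base elimination then give the exocyclic enone, which is used without storage.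

Step 9
Reactants: 17 (3aS,7R,8S,8aS)-7-hydroxy-2,5-dimethylidene-8-(propan-2-yl)octahydroazulen-3(2H)-one
Product: 18 N'-[(3aS,7R,8S,8aR)-7-hydroxy-2,5-dimethylidene-8-(propan-2-yl)octahydroazulen-3(2H)-ylidene]-4-methylbenzenesulfonohydrazide
Conditions: TsNHNH2, MeOH, rt
Reagents that add atoms: 4-methylbenzenesulfonohydrazide, Cc1ccc(cc1)S(=O)(=O)NN
Why: Condensation of the ketone with the sulfonohydrazide to the tosylhydrazone; room temperature and the absence of base are chosen to disfavour conjugate addition to the exocyclic enone.

Step 10
Reactants: 18 N'-[(3aS,7R,8S,8aR)-7-hydroxy-2,5-dimethylidene-8-(propan-2-yl)octahydroazulen-3(2H)-ylidene]-4-methylbenzenesulfonohydrazide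
Product: 20 (3aS,7R,8S,8aR)-2-methyl-5-methylidene-8-(propan-2-yl)-1,3a,4,5,6,7,8,8a-octahydroazulen-7-ol, via allylic diazene 19 (not isolated)
Conditions: catecholborane (3 equiv), CHCl3, 0 °C; NaOAc·3H2O, 60 °C
Reagents that add atoms: none
Why: Catecholborane adds hydride to the C=N carbon, acetate induces loss of sulfinate to give allylic diazene 19, and this loses N2 by a retro-ene hydrogen shift that puts hydrogen on the exocyclic carbon and the double bond between C2 and C3 (reductive 1,3-transposition of an unsaturated tosylhydrazone). The position of the alkene follows from the mechanism, no stereocentre is formed, and the isolated methylidene group is not hydroborated at this temperature.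

Step 11
Reactants: 20 (3aS,7R,8S,8aR)-2-methyl-5-methylidene-8-(propan-2-yl)-1,3a,4,5,6,7,8,8a-octahydroazulen-7-ol
Product: 21 (3aS,5R,7R,8S,8aR)-2-methyl-8-(propan-2-yl)-1,3a,4,6,7,8,8a-heptahydrospiro[azulene-5,2'-oxiran]-7-ol (spiro-epoxide, oxygen on C5 cis to the C7 hydroxyl)
Conditions: VO(acac)2 (5 mol %), tBuOOH, CH2Cl2, 0 °C → rt
Reagents that add atoms: tert-butyl hydroperoxide, CC(C)(C)OO
Why: Hydroxyl-directed vanadium-catalysed epoxidation of a homoallylic alcohol: the axial C7 alkoxide binds the metal and the bound peroxide reaches the C5 methylidene group only from the β face, which sets C5 with its oxygen β. The ring A alkene has no directing group in reach and should not react.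

Step 12
Reactants: 21 (3aS,5R,7R,8S,8aR)-2-methyl-8-(propan-2-yl)-1,3a,4,6,7,8,8a-heptahydrospiro[azulene-5,2'-oxiran]-7-ol
Product: 22 (3aS,5R,7R,8S,8aR)-2,5-dimethyl-8-(propan-2-yl)-1,3a,4,5,6,7,8,8a-octahydroazulene-5,7-diol
Conditions: LiAlH4, THF, 0 °C → rt; aq NaOH work-up
Reagents that add atoms: none
Why: Hydride opens the spiro-epoxide at its unhindered CH2 terminus (SN2), so the β C5–O bond is kept and the epoxide carbon becomes the C5 methyl group.

Step 13
Reactants: 22 (3aS,5R,7R,8S,8aR)-2,5-dimethyl-8-(propan-2-yl)-1,3a,4,5,6,7,8,8a-octahydroazulene-5,7-diol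
Product: 23 (3aS,5R,8S,8aR)-5-hydroxy-2,5-dimethyl-8-(propan-2-yl)-3a,4,5,6,8,8a-hexahydroazulen-7(1H)-one
Conditions: Dess–Martin periodinane, NaHCO3, CH2Cl2, 0 °C → rt
Reagents that add atoms: none
Why: Dess–Martin oxidation of the only secondary alcohol; the tertiary alcohol and the alkene are inert and the buffer prevents β-elimination of the C5 hydroxyl. C8 is now α to a carbonyl with its isopropyl group in the equatorial, thermodynamically preferred position.

Step 14
Reactants: 23 (3aS,5R,8S,8aR)-5-hydroxy-2,5-dimethyl-8-(propan-2-yl)-3a,4,5,6,8,8a-hexahydroazulen-7(1H)-one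
Product: 24 (3aS,5R,7S,8S,8aR)-2,5-dimethyl-8-(propan-2-yl)-1,3a,4,5,6,7,8,8a-octahydroazulene-5,7-diol
Conditions: Me4N+ HB(OAc)3−, MeCN/AcOH (1:1), −30 °C
Reagents that add atoms: none
Why: Evans–Saksena hydroxyl-directed reduction: the axial C5 hydroxyl exchanges onto boron and hands hydride to the β face of C7, so the new hydroxyl is α, trans to O-5, equatorial and trans to the isopropyl group. Axial attack of a small hydride has the same sense, so directing effect and inherent bias should reinforce each other.

Step 15
Reactants: 25 4-hydroxybenzoic acid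
Product: 27 4-[(tert-butyldimethylsilyl)oxy]benzoic acid, via bis-silyl derivative 26 (not isolated)
Conditions: tBuMe2SiCl (2.2 equiv), imidazole, DMF, rt; AcOH, THF/H2O, rt
Reagents that add atoms: tert-butylchlorodimethylsilane, CC(C)(C)[Si](C)(C)Cl
Why: Silylation of both acidic hydroxyls followed by selective hydrolysis of the far more labile silyl ester; the aryl silyl ether is stable to aqueous acetic acid.

Step 16
Reactants: 24 (3aS,5R,7S,8S,8aR)-2,5-dimethyl-8-(propan-2-yl)-1,3a,4,5,6,7,8,8a-octahydroazulene-5,7-diol; 27 4-[(tert-butyldimethylsilyl)oxy]benzoic acid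
Product: 28 (3aS,5R,7S,8S,8aR)-5-hydroxy-2,5-dimethyl-8-(propan-2-yl)-1,3a,4,5,6,7,8,8a-octahydroazulen-7-yl 4-[(tert-butyldimethylsilyl)oxy]benzoate
Conditions: EDC·HCl, DMAP, CH2Cl2, rt
Reagents that add atoms: none
Why: Steglich esterification through the acylpyridinium ion; the secondary equatorial C7 hydroxyl is acylated with retention, while the tertiary axial C5 hydroxyl does not react under carbodiimide conditions.

Step 17
Reactants: 28 (3aS,5R,7S,8S,8aR)-5-hydroxy-2,5-dimethyl-8-(propan-2-yl)-1,3a,4,5,6,7,8,8a-octahydroazulen-7-yl 4-[(tert-butyldimethylsilyl)oxy]benzoate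
Product: 29 (2R,3S,3aS,5R,7S,8S,8aR)-2,3-epoxy-5-hydroxy-2,5-dimethyl-8-(propan-2-yl)decahydroazulen-7-yl 4-[(tert-butyldimethylsilyl)oxy]benzoate
Conditions: VO(acac)2 (10 mol %), tBuOOH, CH2Cl2, rt
Reagents that add atoms: tert-butyl hydroperoxide, CC(C)(C)OO
Why: Hydroxyl-directed vanadium-catalysed epoxidation of a bishomoallylic alcohol: the β-axial C5 alkoxide holds the metal peroxide over the β face of C2=C3 (C3 is the equatorial, upward-tilted neighbour on C3a), which sets C2 and C3 together. The β hydroxyl cannot open the β epoxide from the rear, so no cyclic ether should follow.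

Step 18
Reactants: 29 (2R,3S,3aS,5R,7S,8S,8aR)-2,3-epoxy-5-hydroxy-2,5-dimethyl-8-(propan-2-yl)decahydroazulen-7-yl 4-[(tert-butyldimethylsilyl)oxy]benzoate
Product: 30 (2R,3S,3aS,5R,7S,8S,8aR)-2,3-epoxy-5-hydroxy-2,5-dimethyl-8-(propan-2-yl)decahydroazulen-7-yl 4-hydroxybenzoate
Conditions: Bu4NF, AcOH, THF, 0 °C
Reagents that add atoms: none
Why: Fluoride cleaves the aryl silyl ether rapidly; acetic acid protonates the phenoxide as it forms, so neither the ester nor the epoxide meets a strong base, and acyl migration to O-5 is excluded by the trans-1,3 arrangement.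

## Compound list

1 | methyl 3-methylbutanoate | CC(C)CC(=O)OC | starting material
2 | lithium 1-methoxy-3-methylbut-1-en-1-olate (isopropyl trans to O–Li) | CC(C)/C=C(\OC)[O-].[Li+] | intermediate (not isolated)
3 | (E)-1-methoxy-3-methyl-1-(trimethylsilyloxy)but-1-ene | CC(C)/C=C(\OC)O[Si](C)(C)C | intermediate
4 | 3-bromo-2-methylprop-1-ene | CC(=C)CBr | starting material
5 | 3-iodo-2-methylprop-1-ene | CC(=C)CI | intermediate
6 | cyclopent-2-en-1-one | O=C1C=CCC1 | starting material
7 | methyl (2S)-3-methyl-2-[(1R)-3-(trimethylsilyloxy)cyclopent-2-en-1-yl]butanoate | CC(C)[C@H](C(=O)OC)[C@@H]1CCC(O[Si](C)(C)C)=C1 | intermediate (not isolated)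
8 | tris(dimethylamino)sulfonium (3R)-3-[(2S)-1-methoxy-3-methyl-1-oxobutan-2-yl]cyclopent-1-en-1-olate | CC(C)[C@H](C(=O)OC)[C@@H]1CCC([O-])=C1.CN(C)[S+](N(C)C)N(C)C | intermediate (not isolated)
9 | methyl (2S)-3-methyl-2-[(1R,2S)-2-(2-methylprop-2-en-1-yl)-3-oxocyclopentyl]butanoate | CC(C)[C@H](C(=O)OC)[C@@H]1CCC(=O)[C@H]1CC(C)=C | intermediate
10 | methyl (2S)-3-methyl-2-[(6S,7R)-6-(2-methylprop-2-en-1-yl)-1,4-dioxaspiro[4.4]nonan-7-yl]butanoate | CC(C)[C@H](C(=O)OC)[C@@H]1CCC2(OCCO2)[C@H]1CC(C)=C | intermediate
11 | (2S)-3-methyl-2-[(6S,7S)-6-(2-methylprop-2-en-1-yl)-1,4-dioxaspiro[4.4]nonan-7-yl]butanal | CC(C)[C@H](C=O)[C@@H]1CCC2(OCCO2)[C@H]1CC(C)=C | intermediate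
12 | (3aS,7R,8S,8aS)-3,3-(ethylenedioxy)-5-methylidene-8-(propan-2-yl)decahydroazulen-7-ol | CC(C)[C@H]1[C@@H]2CCC3(OCCO3)[C@H]2CC(=C)C[C@H]1O | intermediate
13 | (3aS,7R,8S,8aS)-7-hydroxy-5-methylidene-8-(propan-2-yl)octahydroazulen-3(2H)-one | CC(C)[C@H]1[C@@H]2CCC(=O)[C@H]2CC(=C)C[C@H]1O | intermediate
14 | dilithium (3aS,7R,8S,8aS)-5-methylidene-7-oxido-8-(propan-2-yl)-1,3a,4,5,6,7,8,8a-octahydroazulen-3-olate | [Li+].[Li+].CC(C)[C@H]1[C@@H]2CC=C([O-])[C@H]2CC(=C)C[C@H]1[O-] | intermediate (not isolated)
15 | (3aS,7R,8S,8aS)-2-[(dimethylamino)methyl]-7-hydroxy-5-methylidene-8-(propan-2-yl)octahydroazulen-3(2H)-one (C2 epimers) | CC(C)[C@H]1[C@@H]2CC(CN(C)C)C(=O)[C@H]2CC(=C)C[C@H]1O | intermediate (not isolated)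
16 | [(3aS,7R,8S,8aS)-7-hydroxy-5-methylidene-3-oxo-8-(propan-2-yl)decahydroazulen-2-yl]-N,N,N-trimethylmethanaminium iodide (C2 epimers) | CC(C)[C@H]1[C@@H]2CC(C[N+](C)(C)C)C(=O)[C@H]2CC(=C)C[C@H]1O.[I-] | intermediate (not isolated)
17 | (3aS,7R,8S,8aS)-7-hydroxy-2,5-dimethylidene-8-(propan-2-yl)octahydroazulen-3(2H)-one | CC(C)[C@H]1[C@@H]2CC(=C)C(=O)[C@H]2CC(=C)C[C@H]1O | intermediate
18 | N'-[(3aS,7R,8S,8aR)-7-hydroxy-2,5-dimethylidene-8-(propan-2-yl)octahydroazulen-3(2H)-ylidene]-4-methylbenzenesulfonohydrazide | CC(C)[C@H]1[C@@H]2CC(=C)C(=NNS(=O)(=O)c3ccc(C)cc3)[C@H]2CC(=C)C[C@H]1O | intermediate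
19 | (3aS,7R,8S,8aR)-3-diazenyl-2,5-dimethylidene-8-(propan-2-yl)decahydroazulen-7-ol (C3 epimers) | CC(C)[C@H]1[C@@H]2CC(=C)C(N=N)[C@H]2CC(=C)C[C@H]1O | intermediate (not isolated)
20 | (3aS,7R,8S,8aR)-2-methyl-5-methylidene-8-(propan-2-yl)-1,3a,4,5,6,7,8,8a-octahydroazulen-7-ol | CC(C)[C@H]1[C@@H]2CC(C)=C[C@H]2CC(=C)C[C@H]1O | intermediate
21 | (3aS,5R,7R,8S,8aR)-2-methyl-8-(propan-2-yl)-1,3a,4,6,7,8,8a-heptahydrospiro[azulene-5,2'-oxiran]-7-ol | CC(C)[C@H]1[C@@H]2CC(C)=C[C@H]2C[C@]3(CO3)C[C@H]1O | intermediate
22 | (3aS,5R,7R,8S,8aR)-2,5-dimethyl-8-(propan-2-yl)-1,3a,4,5,6,7,8,8a-octahydroazulene-5,7-diol | CC(C)[C@H]1[C@@H]2CC(C)=C[C@H]2C[C@@](C)(O)C[C@H]1O | intermediate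
23 | (3aS,5R,8S,8aR)-5-hydroxy-2,5-dimethyl-8-(propan-2-yl)-3a,4,5,6,8,8a-hexahydroazulen-7(1H)-one | CC(C)[C@H]1[C@@H]2CC(C)=C[C@H]2C[C@@](C)(O)CC1=O | intermediate
24 | (3aS,5R,7S,8S,8aR)-2,5-dimethyl-8-(propan-2-yl)-1,3a,4,5,6,7,8,8a-octahydroazulene-5,7-diol | CC(C)[C@H]1[C@@H]2CC(C)=C[C@H]2C[C@@](C)(O)C[C@@H]1O | intermediate
25 | 4-hydroxybenzoic acid | OC(=O)c1ccc(O)cc1 | starting material
26 | tert-butyldimethylsilyl 4-[(tert-butyldimethylsilyl)oxy]benzoate | CC(C)(C)[Si](C)(C)OC(=O)c1ccc(O[Si](C)(C)C(C)(C)C)cc1 | intermediate (not isolated)
27 | 4-[(tert-butyldimethylsilyl)oxy]benzoic acid | CC(C)(C)[Si](C)(C)Oc1ccc(cc1)C(O)=O | intermediate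
28 | (3aS,5R,7S,8S,8aR)-5-hydroxy-2,5-dimethyl-8-(propan-2-yl)-1,3a,4,5,6,7,8,8a-octahydroazulen-7-yl 4-[(tert-butyldimethylsilyl)oxy]benzoate | CC(C)[C@H]1[C@@H]2CC(C)=C[C@H]2C[C@@](C)(O)C[C@@H]1OC(=O)c1ccc(O[Si](C)(C)C(C)(C)C)cc1 | intermediate
29 | (2R,3S,3aS,5R,7S,8S,8aR)-2,3-epoxy-5-hydroxy-2,5-dimethyl-8-(propan-2-yl)decahydroazulen-7-yl 4-[(tert-butyldimethylsilyl)oxy]benzoate | CC(C)[C@H]1[C@@H]2C[C@@]3(C)O[C@H]3[C@H]2C[C@@](C)(O)C[C@@H]1OC(=O)c1ccc(O[Si](C)(C)C(C)(C)C)cc1 | intermediate
30 | (2R,3S,3aS,5R,7S,8S,8aR)-2,3-epoxy-5-hydroxy-2,5-dimethyl-8-(propan-2-yl)decahydroazulen-7-yl 4-hydroxybenzoate (CNP0245441.1) | CC(C)[C@H]1[C@@H]2C[C@@]3(C)O[C@H]3[C@H]2C[C@@](C)(O)C[C@@H]1OC(=O)c1ccc(O)cc1 | target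

## Step count and least certain steps

Total: 18 steps. Longest linear sequence: 16 steps (1, 3 to 14, 16 to 18); steps 2 and 15 are side branches.

**Step 3 (key step).**
- Most likely to go wrong: loss of regio- and stereochemical integrity between the two bond formations. The metal-free cyclopentanone enolate 8 can exchange protons with product 9 before it is alkylated, which leads to polyalkylation, alkylation at the other α-carbon and erosion of the trans relationship.
- Second weakness: incomplete simple diastereoselection at C8 in the open transition state of the Michael stage. This would be met by chromatography at the stage of 9 and, if needed, by base equilibration at the stage of 23, where C8 is again α to a carbonyl and the equatorial isopropyl group is the thermodynamic arrangement.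
- Fallback: 7 is taken out of the flask after the Michael stage, and the second bond is made under neutral conditions with methyl 2-methylprop-2-en-1-yl carbonate F1 (from 2-methylprop-2-en-1-ol and methyl chloroformate) and Pd2(dba)3/dppe (zerovalent palladium) in THF at reflux. Methoxide released by decarboxylation removes the silyl group and the palladium enolate couples with the 2-methylallyl ligand at C3a (Tsuji allylation of a silyl enol ether). No free enolate accumulates, and the sequence returns to 9.

**Step 6.**
- Most likely to go wrong: the hydroxyl emerging on the α face or as a mixture, because a non-bridged or boat-like transition state can compete in a seven-membered closure; the Lewis acid may also ionise the ketal. Hydrogen transfer from C4 instead of the methyl group is less serious, since epoxidation and hydride opening would lead to the same C5 carbinol.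
- Fallback: C7 is set by reagent control. From 11 the cyclisation is run as before; the alcohol with the α hydroxyl, (3aS,7S,8S,8aS)-3,3-(ethylenedioxy)-5-methylidene-8-(propan-2-yl)decahydroazulen-7-ol F2, is oxidised with Dess–Martin periodinane/NaHCO3 to (3aS,8S,8aR)-3,3-(ethylenedioxy)-5-methylidene-8-(propan-2-yl)octahydroazulen-7(1H)-one F3. Reduction with LiBH(sBu)3 at −78 °C, which attacks along the equatorial direction, gives the axial β alcohol 12.

**Step 9 (with step 10).**
- Most likely to go wrong: conjugate addition of the sulfonohydrazide to the exocyclic enone and ring closure to a pyrazoline instead of simple condensation; in step 10, 1,4- in place of 1,2-delivery of hydride.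
- Fallback: from 17, conjugate reduction with LiBH(sBu)3 (2.2 equiv, THF, −78 °C) and trapping of the regiodefined C2=C3 enolate with PhNTf2 gives (3aS,7R,8S,8aS)-7-hydroxy-2-methyl-5-methylidene-8-(propan-2-yl)-1,3a,4,5,6,7,8,8a-octahydroazulen-3-yl trifluoromethanesulfonate F4. Pd(OAc)2/PPh3 with HCO2H and Et3N in DMF (zerovalent palladium formed in the flask) replaces the triflate by hydrogen and returns to 20.

**Step 14.**
- Most likely to go wrong: slow exchange of the hindered tertiary hydroxyl onto boron, so that undirected reduction competes and the control at C7 is lost.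
- Fallback: from 22 the axial C7 hydroxyl is esterified directly with acid 27 under Mitsunobu conditions (PPh3, DIAD, PhMe, 0 °C → rt). The displacement inverts C7, the tertiary hydroxyl does not react, and the route is rejoined at 28 without passing 23 and 24.

**Step 17.**
- Most likely to go wrong: poor facial selectivity if the vanadium alkoxide on C5 does not reach C2=C3 and the small inherent bias of the nearly flat cyclopentene decides; Lewis-acid opening of the product is a lesser concern.
- Fallback: from 28, reagent-controlled Shi epoxidation with the dioxirane of the L-fructose-derived ketone (the enantiomer of the usual D-fructose-derived catalyst), KHSO5 (as 2KHSO5·KHSO4·K2SO4), K2CO3 buffer, MeCN/dimethoxymethane/H2O, 0 °C. By the spiro transition-state model, and by analogy with 1-arylcycloalkenes, this should place oxygen on the β face and return to 29.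

## Further compounds

F1 | step 3 | methyl 2-methylprop-2-en-1-yl carbonate | COC(=O)OCC(C)=C
F2 | step 6 | (3aS,7S,8S,8aS)-3,3-(ethylenedioxy)-5-methylidene-8-(propan-2-yl)decahydroazulen-7-ol | CC(C)[C@H]1[C@@H]2CCC3(OCCO3)[C@H]2CC(=C)C[C@@H]1O
F3 | step 6 | (3aS,8S,8aR)-3,3-(ethylenedioxy)-5-methylidene-8-(propan-2-yl)octahydroazulen-7(1H)-one | CC(C)[C@H]1[C@@H]2CCC3(OCCO3)[C@H]2CC(=C)CC1=O
F4 | step 9 | (3aS,7R,8S,8aS)-7-hydroxy-2-methyl-5-methylidene-8-(propan-2-yl)-1,3a,4,5,6,7,8,8a-octahydroazulen-3-yl trifluoromethanesulfonate | CC(C)[C@H]1[C@@H]2CC(C)=C(OS(=O)(=O)C(F)(F)F)[C@H]2CC(=C)C[C@H]1O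
F0 | step 14 | none | none
F0 | step 17 | none | none
A1 | alternative 1 | 3,5-dihydroxy-3-methyl-7-(2-oxopropyl)-6-(propan-2-yl)cycloheptane-1-carbaldehyde 3,5-acetonide (formyl and 2-oxopropyl trans) | CC(C)[C@H]1[C@H](CC(C)=O)[C@@H](C=O)C[C@]2(C)C[C@@H]1OC(C)(C)O2
A2 | alternative 1 | 5,7-O-isopropylidene-2,5-dimethyl-8-(propan-2-yl)-1,3a,4,5,6,7,8,8a-octahydroazulene-5,7-diol | CC(C)[C@H]1[C@@H]2CC(C)=C[C@H]2C[C@]3(C)C[C@@H]1OC(C)(C)O3
A3 | alternative 2 | 3-methyl-4-[trans-7-(prop-1-yn-1-yl)-1,4-dioxaspiro[4.4]nonan-6-yl]-3-[(triethylsilyl)oxy]butanal | CC#C[C@@H]1CCC2(OCCO2)[C@H]1C[C@@](C)(O[Si](CC)(CC)CC)CC=O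
A4 | alternative 2 | 1,1-(ethylenedioxy)-7-methyl-4-(propan-2-ylidene)-7-[(triethylsilyl)oxy]decahydroazulen-5-ol | CC(C)=C1[C@@H]2CCC3(OCCO3)[C@H]2C[C@@](C)(O[Si](CC)(CC)CC)C[C@@H]1O
A5 | alternative 3 | 2,2,4-trimethyl-6-(4-methylpent-1-en-3-yl)-4-(prop-2-yn-1-yl)-1,3-dioxane | C#CC[C@]1(C)C[C@H](OC(C)(C)O1)[C@@H](C(C)C)C=C
A6 | alternative 3 | 5,7-O-isopropylidene-5,7-dihydroxy-5-methyl-8-(propan-2-yl)-4,5,6,7,8,8a-hexahydroazulen-2(1H)-one | CC(C)[C@H]1[C@@H]2CC(=O)C=C2C[C@]3(C)C[C@@H]1OC(C)(C)O3
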